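Counted in percent of the starting material charged, one mixture went into a closed flask, a dosed flask and two tanks, and I wanted the target each one delivers.

| flask | starting material | coupling partner | initiator | remark | time |
|---|---|---|---|---|---|
| south-east | 0.47 M | 1.41 M | 11 mM | one stirred flow tank at steady state, fed with the mixture as stated, mean residence time 300 s |  |
| west | 0.47 M | 1.41 M (fed, over 24.0 s) | 11 mM | a stirred flask in which coupling partner is dosed at a steady rate over 24.0 s without added volume, worked up at 30 s | 30 s |
| south | 0.47 M | 1.41 M | 11 mM | everything together in a closed stirred flask, run for 30 s | 30 s |
| south-west | 0.47 M | 1.41 M | 11 mM | a single well-mixed tank run continuously and read at steady state, 30 s in it on average |  |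

    initiator → 2 initiating radical (k1 = 0.058 s⁻¹)
    starting material + initiating radical → capped initiator + first chain carrier (k2 = 1.1 × 10⁶ M⁻¹ s⁻¹)
    coupling partner + first chain carrier → target + second chain carrier (k3 = 5700 M⁻¹ s⁻¹)
    starting material + second chain carrier → released group + first chain carrier (k4 = 60000 M⁻¹ s⁻¹)
    first chain carrier → ended carrier (k5 = 50 s⁻¹)
    2 first chain carrier → ended chains (k6 = 5.3 × 10⁷ M⁻¹ s⁻¹)
    target ⇌ isomer of the product (K7 = 28, k7 = 0.029 s⁻¹)
    coupling partner → decomposed reagent (k8 = 0.030 s⁻¹)

- a species is counted by the starting material in it: one ended chains counts as two
- two of one species on the left: rate k times its square, two consumed each time
- the stated concentrations are those of everything mixed, before any reaction; amounts are the same in each set-up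
- the feed brings no volume worth counting
- run time (west): 30 s

* order of the set-ups by the amount of target at the outlet or at the end, in percent of the starting material put in, highest first (south-east / west / south / south-west)
* amount of target at the outlet or at the end, in percent of the starting material put in, south-east
* amount of target at the outlet or at the end, in percent of the starting material put in, west
* amount of target at the outlet or at the end, in percent of the starting material put in, south
* amount of target at the outlet or at the end, in percent of the starting material put in, south-west

I followed the south flask first. In the first instants the initiator broke with a half-life of 12.0 s, while starting material took initiating radicals at 5.17 × 10⁵ s⁻¹, so each became a first chain carrier almost at once.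

In the middle the chain ran. At the start, coupling partner took the first chain carrier at 8040 s⁻¹ and starting material took the second chain carrier at 28200 s⁻¹, so the first chain carrier was the resting state. Step 5 ended it at 50 s⁻¹, much slower than step 3 at the start.

Towards the end, step 8 alone gave coupling partner a half-life of 23.1 s, and target was turning into isomer of the product with a forward constant of 0.029 s⁻¹. Over 30 s in the south flask, that constant times the time comes to 0.870, so this loss was no small correction.

The small thing was the back step, at 0.00104 s⁻¹, slower than the forward step. A flask needs the history of what was made, but a tank at steady state does not. Target stands on the left of step 7 and of no other step, and isomer of the product leaves by the outflow and by the back step. Its balance gives, for mean residence time τ: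

kept share = (one + back·τ) / (one + back·τ + forward·τ)

kept share of the south-west tank, target over target plus isomer of the product: 54.2%, against 53.5% without the back step

kept share of the south-east tank: 13.1%, against 10.3% without the back step

Each target holds one starting material, so target and isomer of the product together cannot pass the charge. The south-west tank could therefore deliver at most 54.2% of the charge as target, and the south-east tank at most 13.1%. I left the amounts made open, and my reckoning stopped at these two ceilings.

The forecast gave south > west > south-west > south-east, with 37.6% for south, 27% for west, 23.5% for south-west and 3.7% for south-east, saying that “the 300 s tank lets decomposition and isomerisation take almost everything”.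

The flasks gave south > west > south-west > south-east: 37.7% in the south flask, 27.0% in the west flask, 23.5% in the south-west tank and 3.69% in the south-east tank. The south-west tank also held 19.8% as isomer of the product. Dividing its target by the kept share 54.2% gives 43.3% of the charge as target plus isomer of the product, which leaves 19.8% as isomer of the product. In the south-east tank, the kept share 13.1% gives 28.2% as the two together and 24.5% as isomer of the product, and the isomer of the product there stood at 24.5%.

The constants were drawn at random within sensible limits, and the outcome is calculated.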